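**Plan**

- Numbering used throughout: oxolane O1, C2, C3 (carries the carbinol carbon C7), C4 (carries the 4-hydroxy-3-methoxybenzyl group), C5.
- The retrosynthesis cuts the two phenol O–benzyl bonds, then C7–aryl (C7 taken back to a ketone and a Weinreb amide), then the ring bond C3–C4, then C4–CH2Ar.
- Enabling feature: C3 carries exocyclic C7 next to benzyl-bearing C4. With C7 at the carboxyl level, the oxolane plus C7 is the ring-contracted image of a 3-benzyltetrahydropyran-4-one (C7 = ring carbonyl, C2 and C5 = its two OCH2 groups).
- Forward: tetrahydropyran-4-one (ring bought) is benzylated through its RAMP hydrazone, the other α-carbon receives a diazo group, and a photochemical Wolff rearrangement in methanol contracts the pyranone to the oxolane ester, the only ring-forming event. Weinreb amide formation, syringyl-lithium addition, ketone reduction and debenzylation follow.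
- Stereochemistry: C4 comes from the auxiliary-controlled alkylation and is carried through the 1,2-shift with retention; C3 is set by methoxide equilibration to the trans ester; C7 is set by CBS reduction, which the Felkin–Anh bias is expected to reinforce.

Key step: step 7

Remark: the facial sense of the hydrazone alkylation is assumed to follow the chelated azaenolate model (R auxiliary giving the S ketone here); the C=N geometry of hydrazone 6 is left open because both isomers hydrolyse to the same ketone.

**Route**

Step 1
Reactants: 1 4-(benzyloxy)-3-methoxybenzyl alcohol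
Product: 2 4-(benzyloxy)-3-methoxybenzyl bromide
Conditions: PBr3 (0.4 equiv), Et2O, 0 °C
Reagents that add atoms: phosphorus tribromide, BrP(Br)Br
Why: Bromination of a benzylic alcohol with PBr3 (SN2 displacement of the dibromophosphite) is routine for this electron-rich system, and the aryl benzyl ether is inert to it.

Step 2
Reactants: 3 tetrahydro-4H-pyran-4-one
Product: 4 (R)-2-(methoxymethyl)-N-(tetrahydro-4H-pyran-4-ylidene)pyrrolidin-1-amine
Conditions: RAMP, cyclohexane, 4 Å MS, 60 °C
Reagents that add atoms: RAMP [(R)-1-amino-2-(methoxymethyl)pyrrolidine], COC[C@H]1CCCN1N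
Why: Condensation of the unhindered ketone with the N-amino group gives the hydrazone on removal of water (hydrazone formation), and the symmetry of the ketone means a single hydrazone results.

Step 3
Reactants: 4 (R)-2-(methoxymethyl)-N-(tetrahydro-4H-pyran-4-ylidene)pyrrolidin-1-amine; 2 4-(benzyloxy)-3-methoxybenzyl bromide
Product: 6 (R)-N-[(3R)-3-[4-(benzyloxy)-3-methoxybenzyl]tetrahydro-4H-pyran-4-ylidene]-2-(methoxymethyl)pyrrolidin-1-amine, via lithium azaenolate 5 (not isolated)
Conditions: LiN(i-Pr)2, THF, −78 °C; then 2, −100 → −20 °C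
Reagents that add atoms: none
Why: Enders RAMP-hydrazone alkylation: deprotonation gives the lithium azaenolate with lithium chelated by the methoxymethyl arm, the benzylic bromide attacks the exposed face, and by the established facial rule of this auxiliary family the R auxiliary sets the new ring centre in the sense that becomes S in ketone 7 (descriptor R in the hydrazone because C=N ranks below CH2O).

Step 4
Reactants: 6 (R)-N-[(3R)-3-[4-(benzyloxy)-3-methoxybenzyl]tetrahydro-4H-pyran-4-ylidene]-2-(methoxymethyl)pyrrolidin-1-amine
Product: 7 (S)-3-[4-(benzyloxy)-3-methoxybenzyl]tetrahydro-4H-pyran-4-one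
Conditions: sat. aq. (CO2H)2, Et2O, rt
Reagents that add atoms: water, O
Why: Two-phase hydrolysis of the hydrazone with oxalic acid is mild enough to free the α-branched ketone without enolising the new centre, and the auxiliary passes into the aqueous layer as its oxalate for recovery.

Step 5
Reactants: 7 (S)-3-[4-(benzyloxy)-3-methoxybenzyl]tetrahydro-4H-pyran-4-one
Product: 9 (5S)-5-[4-(benzyloxy)-3-methoxybenzyl]-3-(trifluoroacetyl)tetrahydro-4H-pyran-4-one, via lithium enolate 8 (not isolated)
Conditions: LiN(SiMe3)2, THF, −78 °C; CF3CO2CH2CF3; 1 M HCl work-up; used crude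
Reagents that add atoms: 2,2,2-trifluoroethyl trifluoroacetate, O=C(OCC(F)(F)F)C(F)(F)F
Why: Kinetic deprotonation with the hindered amide base at −78 °C takes the unsubstituted α-CH2 and not the benzylated methine, and Claisen-type C-acylation of that enolate with the trifluoroacetate ester activates only this carbon while the benzyl-bearing centre stays untouched.

Step 6
Reactants: 9 (5S)-5-[4-(benzyloxy)-3-methoxybenzyl]-3-(trifluoroacetyl)tetrahydro-4H-pyran-4-one
Product: 10 (5S)-5-[4-(benzyloxy)-3-methoxybenzyl]-3-diazotetrahydro-4H-pyran-4-one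
Conditions: MsN3, Et3N, H2O (1 equiv), MeCN, rt
Reagents that add atoms: methanesulfonyl azide, CS(=O)(=O)N=[N+]=[N-]
Why: Detrifluoroacetylative Regitz diazo transfer: the enolate of the 1,3-dicarbonyl adds to the sulfonyl azide and the adduct collapses with loss of the trifluoroacetyl group as the N-sulfonyl amide, so the diazo group lands on the one α-carbon that can bear it, and Et3N is too weak to enolise toward the benzyl-bearing methine.

Step 7
Reactants: 10 (5S)-5-[4-(benzyloxy)-3-methoxybenzyl]-3-diazotetrahydro-4H-pyran-4-one
Product: 13 methyl (3R,4R)-4-[4-(benzyloxy)-3-methoxybenzyl]tetrahydrofuran-3-carboxylate, via oxolanylidene ketene 11 (not isolated), via C3-epimeric methyl ester 12 (not isolated)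
Conditions: hν (medium-pressure Hg lamp, Pyrex, λ > 300 nm), MeOH, 15 °C; then NaOMe (0.3 equiv), 40 °C; AcOH
Reagents that add atoms: methanol, CO
Why: Excitation of the diazo ketone, which the ring holds s-cis, expels N2 while the benzyl-bearing ring carbon shifts from the carbonyl carbon to the diazo carbon (Wolff rearrangement), and the resulting ketene 11 adds methanol to give ester 12. The closest known reaction type is the photochemical ring contraction of cyclic α-diazo ketones, as in 2-diazocyclohexanone going to a cyclopentanecarboxylate. The oxolane closes by this 1,2-alkyl shift, a ring contraction in which the new C3–C4 bond forms as the old C4–C7 bond breaks, so no chain cyclisation is involved. The migrating carbon keeps its configuration, so the alkylation-derived centre becomes C4 (R) unchanged, whereas the new centre C3 arises by protonation of the ester enol, kinetically mostly anti to the benzyl group (cis ester), and is then brought to the trans 3R arrangement by NaOMe equilibration in the same flask under thermodynamic control by the C4 substituent. The step needs migration to beat carbene chemistry (O–H insertion into methanol, 1,2-hydride shift from the adjacent OCH2) and needs the right carbon to migrate: the locked s-cis geometry favours the concerted shift, and the carbonyl carbon carries only one substituent besides the diazo carbon, so the migrating group is fixed. Light above 300 nm excites the diazo ketone and not the benzyl aryl ethers.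

Step 8
Reactants: 13 methyl (3R,4R)-4-[4-(benzyloxy)-3-methoxybenzyl]tetrahydrofuran-3-carboxylate
Product: 14 (3R,4R)-4-[4-(benzyloxy)-3-methoxybenzyl]-N-methoxy-N-methyltetrahydrofuran-3-carboxamide
Conditions: MeNH(OMe)·HCl, i-PrMgCl, THF, −20 → 0 °C
Reagents that add atoms: N,O-dimethylhydroxylamine hydrochloride, CNOC.Cl
Why: Direct conversion of the methyl ester into the Weinreb amide with the chloromagnesium amide of N,O-dimethylhydroxylamine (Weinreb amidation) is standard, and any enolisation at C3 only returns the thermodynamically preferred trans isomer.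

Step 9
Reactants: 15 4-bromo-2,6-dimethoxyphenol
Product: 16 2-(benzyloxy)-5-bromo-1,3-dimethoxybenzene
Conditions: BnBr, K2CO3, DMF, 50 °C
Reagents that add atoms: benzyl bromide, BrCc1ccccc1
Why: Williamson etherification of the hindered but acidic phenol with benzyl bromide and carbonate is routine and gives the same protecting group as on the other ring, so that one final operation removes both.

Step 10
Reactants: 16 2-(benzyloxy)-5-bromo-1,3-dimethoxybenzene; 14 (3R,4R)-4-[4-(benzyloxy)-3-methoxybenzyl]-N-methoxy-N-methyltetrahydrofuran-3-carboxamide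
Product: 18 [(3R,4R)-4-[4-(benzyloxy)-3-methoxybenzyl]tetrahydrofuran-3-yl][4-(benzyloxy)-3,5-dimethoxyphenyl]methanone, via aryllithium 17 (not isolated)
Conditions: n-BuLi, THF, −78 °C; then 14, −78 → 0 °C; aq. NH4Cl
Reagents that add atoms: none
Why: Bromine–lithium exchange gives the aryllithium, which adds once to the Weinreb amide because the chelated tetrahedral adduct survives until quench (Weinreb ketone synthesis), and the trans ring configuration is the stable one at the ketone stage.

Step 11
Reactants: 18 [(3R,4R)-4-[4-(benzyloxy)-3-methoxybenzyl]tetrahydrofuran-3-yl][4-(benzyloxy)-3,5-dimethoxyphenyl]methanone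
Product: 19 (S)-[(3R,4R)-4-[4-(benzyloxy)-3-methoxybenzyl]tetrahydrofuran-3-yl][4-(benzyloxy)-3,5-dimethoxyphenyl]methanol
Conditions: (R)-Me-CBS oxazaborolidine [(R)-1-methyl-3,3-diphenyltetrahydro-1H,3H-pyrrolo[1,2-c][1,3,2]oxazaborole] (0.3 equiv), BH3·SMe2, THF, −20 °C; MeOH
Reagents that add atoms: none
Why: Corey–Bakshi–Shibata reduction: with the aryl group as the larger ketone substituent the R oxazaborolidine delivers hydride to the face that gives the S carbinol, the same face that Felkin–Anh addition anti to C4 is expected to favour, so catalyst and substrate should be matched.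

Step 12
Reactants: 19 (S)-[(3R,4R)-4-[4-(benzyloxy)-3-methoxybenzyl]tetrahydrofuran-3-yl][4-(benzyloxy)-3,5-dimethoxyphenyl]methanol
Product: 20 (S)-[(3R,4R)-4-(4-hydroxy-3-methoxybenzyl)tetrahydrofuran-3-yl](4-hydroxy-3,5-dimethoxyphenyl)methanol
Conditions: H2 (1 atm), 10% Pd/C, EtOAc, rt
Reagents that add atoms: none
Why: Hydrogenolysis of the two aryl benzyl ethers over Pd/C in a neutral aprotic solvent is much faster than cleavage of the benzylic C7–OH bond, so stopping at the hydrogen uptake for two benzyl groups should leave the three stereocentres and the carbinol intact.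

**Compound list**

1 | 4-(benzyloxy)-3-methoxybenzyl alcohol | COc1cc(CO)ccc1OCc1ccccc1 | starting material
2 | 4-(benzyloxy)-3-methoxybenzyl bromide | COc1cc(CBr)ccc1OCc1ccccc1 | intermediate
3 | tetrahydro-4H-pyran-4-one | O=C1CCOCC1 | starting material
4 | (R)-2-(methoxymethyl)-N-(tetrahydro-4H-pyran-4-ylidene)pyrrolidin-1-amine | COC[C@H]1CCCN1N=C1CCOCC1 | intermediate
5 | lithium (3,6-dihydro-2H-pyran-4-yl)[(R)-2-(methoxymethyl)pyrrolidin-1-yl]amide, the azaenolate of 4 (not isolated) | COC[C@H]1CCCN1N([Li])C1=CCOCC1 | intermediate
6 | (R)-N-[(3R)-3-[4-(benzyloxy)-3-methoxybenzyl]tetrahydro-4H-pyran-4-ylidene]-2-(methoxymethyl)pyrrolidin-1-amine (C=N geometry not specified) | COC[C@H]1CCCN1N=C1CCOC[C@@H]1Cc1ccc(OCc2ccccc2)c(OC)c1 | intermediate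
7 | (S)-3-[4-(benzyloxy)-3-methoxybenzyl]tetrahydro-4H-pyran-4-one | COc1cc(C[C@H]2COCCC2=O)ccc1OCc1ccccc1 | intermediate
8 | lithium (3S)-3-[4-(benzyloxy)-3-methoxybenzyl]-3,6-dihydro-2H-pyran-4-olate, the kinetic enolate of 7 (not isolated) | [Li]OC1=CCOC[C@@H]1Cc1ccc(OCc2ccccc2)c(OC)c1 | intermediate
9 | (5S)-5-[4-(benzyloxy)-3-methoxybenzyl]-3-(trifluoroacetyl)tetrahydro-4H-pyran-4-one (drawn as the diketone, largely enolised, C3 not defined) | COc1cc(C[C@H]2COCC(C(=O)C(F)(F)F)C2=O)ccc1OCc1ccccc1 | intermediate
10 | (5S)-5-[4-(benzyloxy)-3-methoxybenzyl]-3-diazotetrahydro-4H-pyran-4-one | COc1cc(C[C@H]2COCC(=[N+]=[N-])C2=O)ccc1OCc1ccccc1 | intermediate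
11 | [(4R)-4-[4-(benzyloxy)-3-methoxybenzyl]dihydrofuran-3(2H)-ylidene]methanone, the ketene (not isolated) | COc1cc(C[C@H]2COCC2=C=O)ccc1OCc1ccccc1 | intermediate
12 | methyl (4R)-4-[4-(benzyloxy)-3-methoxybenzyl]tetrahydrofuran-3-carboxylate, C3 epimer mixture with the cis 3S,4R ester expected to predominate (not isolated) | COc1cc(C[C@H]2COCC2C(=O)OC)ccc1OCc1ccccc1 | intermediate
13 | methyl (3R,4R)-4-[4-(benzyloxy)-3-methoxybenzyl]tetrahydrofuran-3-carboxylate | COc1cc(C[C@H]2COC[C@@H]2C(=O)OC)ccc1OCc1ccccc1 | intermediate
14 | (3R,4R)-4-[4-(benzyloxy)-3-methoxybenzyl]-N-methoxy-N-methyltetrahydrofuran-3-carboxamide | COc1cc(C[C@H]2COC[C@@H]2C(=O)N(C)OC)ccc1OCc1ccccc1 | intermediate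
15 | 4-bromo-2,6-dimethoxyphenol | COc1cc(Br)cc(OC)c1O | starting material
16 | 2-(benzyloxy)-5-bromo-1,3-dimethoxybenzene | COc1cc(Br)cc(OC)c1OCc1ccccc1 | intermediate
17 | [4-(benzyloxy)-3,5-dimethoxyphenyl]lithium (not isolated) | [Li]c1cc(OC)c(OCc2ccccc2)c(OC)c1 | intermediate
18 | [(3R,4R)-4-[4-(benzyloxy)-3-methoxybenzyl]tetrahydrofuran-3-yl][4-(benzyloxy)-3,5-dimethoxyphenyl]methanone | COc1cc(C[C@H]2COC[C@@H]2C(=O)c2cc(OC)c(OCc3ccccc3)c(OC)c2)ccc1OCc1ccccc1 | intermediate
19 | (S)-[(3R,4R)-4-[4-(benzyloxy)-3-methoxybenzyl]tetrahydrofuran-3-yl][4-(benzyloxy)-3,5-dimethoxyphenyl]methanol | COc1cc(C[C@H]2COC[C@@H]2[C@H](O)c2cc(OC)c(OCc3ccccc3)c(OC)c2)ccc1OCc1ccccc1 | intermediate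
20 | (S)-[(3R,4R)-4-(4-hydroxy-3-methoxybenzyl)tetrahydrofuran-3-yl](4-hydroxy-3,5-dimethoxyphenyl)methanol | COc1cc(C[C@H]2COC[C@@H]2[C@H](O)c2cc(OC)c(O)c(OC)c2)ccc1O | target

**Step count**

Total: 12 steps. Longest linear sequence: 10 steps (3 to 20 through steps 2–8 and 10–12); steps 1 and 9 prepare the two side fragments.

**Steps most likely to fail, with fallbacks**

Step 7. The ring contraction itself is expected to be dependable; the weak point is its stereochemical finish. Protonation of the ester enol on the face away from the benzyl group should give mainly the cis ester, and the methoxide equilibration meant to correct this may stop at a modest trans excess or lose material through ring-opening β-elimination. The fallback moves the thermodynamic correction to a later, more acidic and more biased carbonyl compound. It sets out from the C3-epimeric ester 12, isolated after irradiation without the methoxide treatment. Amidation under the conditions of step 8 would give the Weinreb amide epimer mixture F1. Addition of aryllithium 17 as in step 10 would give the aryl ketone epimer mixture F2. DBU in CH2Cl2 at room temperature should then equilibrate F2 at the α-position of the aryl ketone, where the bulkier aroyl group is expected to enforce the trans arrangement more strongly, and the sequence comes back to the route at 18.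

Step 11. The oxazaborolidine may fail to tell the aryl group from the α-branched oxolanyl group, giving poor facial selectivity at C7. The fallback gives up catalyst control for substrate control. It sets out from 18, which would be reduced with LiBH(s-Bu)3 in THF at −78 °C; Felkin–Anh addition anti to C4 is predicted to give the S carbinol, so the sequence comes back to the route at 19. The 7R carbinol F3, separated by chromatography, would be returned to 18 by Dess–Martin oxidation and resubmitted.

Step 12. Once the para-phenol is free, hydrogenolysis of the activated benzylic C7–O bond may compete with removal of the benzyl ethers, leading to over-reduction. The fallback removes the benzyl groups before the carbinol exists and changes the phenol protection. It sets out from 18, where hydrogenolysis (H2, Pd/C, EtOAc) should give the bisphenol ketone F4, which has no benzylic C–O single bond to lose. TBSCl and imidazole in DMF would give the bis(tert-butyldimethylsilyl) ether ketone F5. Reduction as in step 11 would give the silyl-protected S carbinol F6. Bu4NF buffered with AcOH in THF at 0 °C would then release both phenols without hydrogen, coming back to the route at 20.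

**Further compounds**

F1 | step 7 | (4R)-4-[4-(benzyloxy)-3-methoxybenzyl]-N-methoxy-N-methyltetrahydrofuran-3-carboxamide, C3 epimer mixture | COc1cc(C[C@H]2COCC2C(=O)N(C)OC)ccc1OCc1ccccc1
F2 | step 7 | [(4R)-4-[4-(benzyloxy)-3-methoxybenzyl]tetrahydrofuran-3-yl][4-(benzyloxy)-3,5-dimethoxyphenyl]methanone, C3 epimer mixture | COc1cc(C[C@H]2COCC2C(=O)c2cc(OC)c(OCc3ccccc3)c(OC)c2)ccc1OCc1ccccc1
F3 | step 11 | (R)-[(3R,4R)-4-[4-(benzyloxy)-3-methoxybenzyl]tetrahydrofuran-3-yl][4-(benzyloxy)-3,5-dimethoxyphenyl]methanol | COc1cc(C[C@H]2COC[C@@H]2[C@@H](O)c2cc(OC)c(OCc3ccccc3)c(OC)c2)ccc1OCc1ccccc1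
F4 | step 12 | [(3R,4R)-4-(4-hydroxy-3-methoxybenzyl)tetrahydrofuran-3-yl](4-hydroxy-3,5-dimethoxyphenyl)methanone | COc1cc(C[C@H]2COC[C@@H]2C(=O)c2cc(OC)c(O)c(OC)c2)ccc1O
F5 | step 12 | [(3R,4R)-4-[4-(tert-butyldimethylsilyloxy)-3-methoxybenzyl]tetrahydrofuran-3-yl][4-(tert-butyldimethylsilyloxy)-3,5-dimethoxyphenyl]methanone | COc1cc(C[C@H]2COC[C@@H]2C(=O)c2cc(OC)c(O[Si](C)(C)C(C)(C)C)c(OC)c2)ccc1O[Si](C)(C)C(C)(C)C
F6 | step 12 | (S)-[(3R,4R)-4-[4-(tert-butyldimethylsilyloxy)-3-methoxybenzyl]tetrahydrofuran-3-yl][4-(tert-butyldimethylsilyloxy)-3,5-dimethoxyphenyl]methanol | COc1cc(C[C@H]2COC[C@@H]2[C@H](O)c2cc(OC)c(O[Si](C)(C)C(C)(C)C)c(OC)c2)ccc1O[Si](C)(C)C(C)(C)C
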